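**Retrosynthetic overview**

1. Ring B is a cyclohexene whose only double bond (C7=C8, abietane numbering) lies opposite the ring-fusion bond C5–C10. Cutting C5–C6 and C9–C10 is therefore a retro-Diels–Alder to a C6=C7–C8=C9 diene and a C5=C10 dienophile.
2. The trans relation of H5 and the C10 methyl is the (E)-geometry of an open-chain 2-methyl-2-enal, with C1 as the activating formyl group. The C8 carboxyl (as CH2OSi) and the C9 side chain map onto a 3-substituted vinylallene, whose sp carbon becomes an exocyclic C9=C11 methylene, so the cycloaddition does not have to set C9.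
3. Ring order: ring B first (asymmetric Diels–Alder, sets C5 and C10), then ring A (C4 dialkylation, the second alkylation setting C4, followed by ring-closing metathesis at C1=C2).
4. C9 and the keto side chain come from face-selective hydroboration of C9=C11 and boron-to-carbon transfer to an α-bromo ketone. The end game is C1=C2 hydrogenation, oxidation of C14 to the acid and ester cleavage.

Key step: step 4

Remark: atoms carry the abietane numbers of the target (C1–C20); β is the face of the C10 methyl group.

Assumption: the (S)-prolinol-derived oxazaborolidinium ion is taken to leave open the face of the enal that is Re at C10, as the usual pre-transition-state model for 2-substituted enals predicts; if the sense is the reverse, the (R)-catalyst is used with no other change.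

**Step 1**
Reactants: 1 4-chlorobut-2-yn-1-ol
Product: 2 tert-butyl[(4-chlorobut-2-yn-1-yl)oxy]dimethylsilane
Conditions: TBSCl, imidazole, CH2Cl2, 0 °C → rt
Reagents that add atoms: tert-butyldimethylsilyl chloride, CC(C)(C)[Si](C)(C)Cl
Why: Standard silyl ether formation on a primary propargylic alcohol masks the future C14 oxygen, and no stereocentre is involved.

**Step 2**
Reactants: 2 tert-butyl[(4-chlorobut-2-yn-1-yl)oxy]dimethylsilane
Product: 3 tert-butyl[(2-ethenylbuta-2,3-dien-1-yl)oxy]dimethylsilane (vinylallene CH2=C=C(CH2OTBS)–CH=CH2)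
Conditions: CH2=CHMgBr, CuBr·SMe2 (10 mol %), THF, −78 → 0 °C
Reagents that add atoms: vinylmagnesium bromide, C=C[Mg]Br
Why: Copper-catalysed SN2' substitution of a primary propargylic chloride by a Grignard reagent is the standard entry to allenes and puts the vinyl group on the alkyne carbon remote from chloride; the allene has a CH2 terminus and is achiral.

**Step 3**
Reactants: 4 tert-butyl acetate, 5 3-ethoxy-2-methylprop-2-enal
Product: 7 tert-butyl (3E)-4-methyl-5-oxopent-3-enoate, via lithium aldolate 6 (not isolated)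
Conditions: LiN(iPr)2, THF, −78 °C; 5, −78 °C; then 1 M HCl, THF, 0 °C → rt
Reagents that add atoms: water, O
Why: Aldol addition of the ester enolate to the formyl group of the vinylogous formate, followed by acid-induced allylic transposition and hydrolysis of the enol ether with loss of ethanol, is the established three-carbon enal homologation and should give the thermodynamically favoured (E)-2-methyl-2-enal with no stereocentre.

**Step 4**
Reactants: 3 vinylallene tert-butyl[(2-ethenylbuta-2,3-dien-1-yl)oxy]dimethylsilane, 7 tert-butyl (3E)-4-methyl-5-oxopent-3-enoate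
Product: 8 tert-butyl 2-[(1S,6S)-4-({[tert-butyl(dimethyl)silyl]oxy}methyl)-6-formyl-6-methyl-5-methylidenecyclohex-3-en-1-yl]acetate (ring B; C10 methyl and C5 CH2CO2tBu arm cis, both β; formyl α)
Conditions: 3 (1.5 equiv), (S)-3,3-diphenyl-1-(2-methylphenyl)tetrahydro-1H,3H-pyrrolo[1,2-c][1,3,2]oxazaborole (C24H24BNO, 20 mol %), HN(SO2CF3)2 (18 mol %), CH2Cl2, −78 → −40 °C
Reagents that add atoms: none
Why: Proposed new method: the protonated oxazaborolidine binds the formyl oxygen of 7 (s-trans enal) and vinylallene 3 adds in a concerted, asynchronous [4+2] cycloaddition in which the vinyl CH2 terminus (C6) bonds to the enal β-carbon (C5) ahead of the sp allene carbon (C9) bonding to the α-carbon (C10); the closest known reaction types are the oxazaborolidinium-catalysed enantioselective Diels–Alder reactions of 2-methyl-2-enals with open-chain dienes and the Lewis-acid-promoted Diels–Alder reactions of vinylallenes with enals, which have not been combined. Ring B is the only ring closed and it is closed in the intermolecular [4+2] mode. C5 and C10 are formed together: their relative configuration (C10 methyl cis to the C5 acetate arm, the later trans ring fusion) is the suprafacial copy of the (E)-geometry of 7, and their absolute configuration is set by the catalyst, which leaves open the face of 7 that is Re at C10. C9 emerges as an sp2 carbon (exocyclic methylene), so the endo/exo orientation of the diene has no stereochemical consequence and only regio- and enantiofacial selectivity are needed. Regioselectivity is secured by the formyl group (largest LUMO coefficient at C5) and by the diene (larger HOMO coefficient at the vinyl terminus C6, hyperconjugative donation from the allene CH2), and the unhindered sp carbon is what makes bond formation to the fully substituted C10 easy.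

**Step 5**
Reactants: 8 cycloadduct aldehyde
Product: 9 tert-butyl 2-[4-({[tert-butyl(dimethyl)silyl]oxy}methyl)-6-ethenyl-6-methyl-5-methylidenecyclohex-3-en-1-yl]acetate (configuration as 8: vinyl α, methyl β, C5 arm β)
Conditions: Ph3PCH3Br, KOtBu, THF, 0 °C; then 8, 0 °C → rt
Reagents that add atoms: methyltriphenylphosphonium bromide, C[P+](c1ccccc1)(c1ccccc1)c1ccccc1.[Br-]
Why: Wittig methylenation of a non-enolisable neopentyl aldehyde with a non-stabilised ylide is reliable, forms no stereocentre and cannot epimerise the quaternary C10.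

**Step 6**
Reactants: 9 vinyl ester
Product: 10 tert-butyl 2-[4-({[tert-butyl(dimethyl)silyl]oxy}methyl)-6-ethenyl-6-methyl-5-methylidenecyclohex-3-en-1-yl]pent-4-enoate (C4 allylated, mixture of C4 epimers)
Conditions: LiN(iPr)2, THF, −78 °C; allyl bromide, −78 → 0 °C
Reagents that add atoms: allyl bromide, C=CCBr
Why: Ester enolate alkylation with a reactive allylic halide at C4, the only acidic position, brings in C3 and C2; the C4 stereocentre forms as a mixture that is erased by enolisation in step 7.

**Step 7**
Reactants: 10 allylated ester (both C4 epimers)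
Product: 11 tert-butyl 2-[4-({[tert-butyl(dimethyl)silyl]oxy}methyl)-6-ethenyl-6-methyl-5-methylidenecyclohex-3-en-1-yl]-2-methylpent-4-enoate (quaternary C4 bearing CH3 = C19, allyl and CO2tBu = C18; configuration as in the SMILES)
Conditions: LiN(iPr)2, THF–DMPU, −78 °C; MeI, −78 → −20 °C
Reagents that add atoms: iodomethane, CI
Why: In this second ester enolate alkylation both C4 epimers of 10 converge on one enolate in which H5 eclipses the enolate double bond (allylic 1,3-strain), the face turned to the fully substituted C10 is blocked, and MeI should enter from the C6 side, which after ring closure places CH3 β (C19) and CO2tBu α (C18).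

**Step 8**
Reactants: 11 quaternary diene ester
Product: 12 tert-butyl 6-({[tert-butyl(dimethyl)silyl]oxy}methyl)-1,4a-dimethyl-5-methylidene-1,2,4a,5,8,8a-hexahydronaphthalene-1-carboxylate (trans-fused; C10 CH3 β, H5 α, C4 CH3 β and CO2tBu α; C1=C2, C7=C8 and exocyclic C9=C11)
Conditions: second-generation Grubbs catalyst RuCl2(=CHPh)(PCy3)(H2IMes) (5 mol %), CH2Cl2, 40 °C
Reagents that add atoms: none
Why: Ring-closing olefin metathesis of the C10 vinyl and C4 allyl groups, which sit trans-diequatorial on ring B, closes ring A as a cyclohexene with no new stereocentre, and the C9 methylene cannot compete because closure onto it would give a bridgehead olefin.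

**Step 9**
Reactants: 12 bicyclic triene ester, 13 1-bromo-3-methylbutan-2-one
Product: 15 tert-butyl 6-({[tert-butyl(dimethyl)silyl]oxy}methyl)-1,4a-dimethyl-5-(4-methyl-3-oxopentyl)-1,2,4a,5,8,8a-hexahydronaphthalene-1-carboxylate (H9 α, side chain β), via B-alkyl-9-BBN adduct 14 (not isolated)
Conditions: 9-BBN (1.2 equiv), THF, 0 °C → rt; then 13, potassium 2,6-di-tert-butylphenoxide, THF, 0 °C → rt
Reagents that add atoms: none
Why: 9-BBN should add to the terminal carbon of the exocyclic 1,1-disubstituted C9=C11 bond much faster than to the ring olefins and deliver hydrogen to C9 from the α-face, anti to the axial C10 methyl (H9 α), after which the primary B-alkyl group is transferred to the enolate of the α-bromo ketone by 1,2-migration with loss of bromide (the known α-alkylation of α-halo ketones with B-alkyl-9-BBN).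

**Step 10**
Reactants: 15 keto diene ester
Product: 16 tert-butyl 6-({[tert-butyl(dimethyl)silyl]oxy}methyl)-1,4a-dimethyl-5-(4-methyl-3-oxopentyl)-1,2,3,4,4a,5,8,8a-octahydronaphthalene-1-carboxylate (ring A saturated; stereocentres unchanged)
Conditions: H2 (1 atm), RhCl(PPh3)3 (10 mol %), benzene, rt
Reagents that add atoms: none
Why: Homogeneous hydrogenation with RhCl(PPh3)3 reduces the cis-disubstituted C1=C2 bond and should leave the trisubstituted C7=C8 bond and the ketone untouched, with no stereocentre formed.

**Step 11**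
Reactants: 16 silyl ether
Product: 17 tert-butyl 6-(hydroxymethyl)-1,4a-dimethyl-5-(4-methyl-3-oxopentyl)-1,2,3,4,4a,5,8,8a-octahydronaphthalene-1-carboxylate (C14 allylic alcohol)
Conditions: Bu4NF, THF, 0 °C
Reagents that add atoms: none
Why: Fluoride-induced cleavage of the primary silyl ether is selective and leaves the tert-butyl ester, the ketone and all stereocentres unchanged.

**Step 12**
Reactants: 17 allylic alcohol
Product: 18 tert-butyl 6-formyl-1,4a-dimethyl-5-(4-methyl-3-oxopentyl)-1,2,3,4,4a,5,8,8a-octahydronaphthalene-1-carboxylate (C14 enal conjugated with C7=C8)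
Conditions: MnO2, CH2Cl2, rt
Reagents that add atoms: none
Why: MnO2 oxidises the primary allylic alcohol selectively to the conjugated aldehyde; C9 is cross-conjugated to the new carbonyl group and is not epimerised.

**Step 13**
Reactants: 18 enal
Product: 19 5-(tert-butoxycarbonyl)-5,8a-dimethyl-1-(4-methyl-3-oxopentyl)-1,4,4a,5,6,7,8,8a-octahydronaphthalene-2-carboxylic acid (C14 acid, C18 tert-butyl ester of the target)
Conditions: NaClO2, NaH2PO4, 2-methyl-2-butene, t-BuOH–H2O, 0 °C → rt
Reagents that add atoms: sodium chlorite, [Na+].[O-]Cl=O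
Why: Pinnick oxidation converts the α,β-unsaturated aldehyde into the acid without touching the olefin, the ketone or any stereocentre, hypochlorous acid being trapped by 2-methyl-2-butene.

**Step 14**
Reactants: 19 acid tert-butyl ester
Product: 20 the target, (4R,5R,9R,10S)-13-oxo-13,14-secoabiet-7-ene-14,18-dioic acid
Conditions: CF3CO2H–CH2Cl2 (1:4), 0 °C → rt
Reagents that add atoms: none
Why: Acidolysis of the tert-butyl ester by alkyl–oxygen cleavage (loss of isobutene) is insensitive to the hindrance at C4 and leaves the enoic acid, the ketone and all four stereocentres intact.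

**Compound list**

1 | 4-chlorobut-2-yn-1-ol | OCC#CCCl | starting material
2 | tert-butyl[(4-chlorobut-2-yn-1-yl)oxy]dimethylsilane | ClCC#CCO[Si](C)(C)C(C)(C)C | intermediate
3 | tert-butyl[(2-ethenylbuta-2,3-dien-1-yl)oxy]dimethylsilane (vinylallene) | C=C=C(C=C)CO[Si](C)(C)C(C)(C)C | intermediate
4 | tert-butyl acetate | CC(=O)OC(C)(C)C | starting material
5 | 3-ethoxy-2-methylprop-2-enal | CCOC=C(C)C=O | starting material
6 | lithium aldolate of tert-butyl 5-ethoxy-3-hydroxy-4-methylpent-4-enoate (not isolated) | CCOC=C(C)C([O-])CC(=O)OC(C)(C)C.[Li+] | intermediate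
7 | tert-butyl (3E)-4-methyl-5-oxopent-3-enoate | O=C/C(C)=C/CC(=O)OC(C)(C)C | intermediate
8 | tert-butyl 2-[(1S,6S)-4-({[tert-butyl(dimethyl)silyl]oxy}methyl)-6-formyl-6-methyl-5-methylidenecyclohex-3-en-1-yl]acetate | O=C[C@]1(C)C(=C)C(CO[Si](C)(C)C(C)(C)C)=CC[C@H]1CC(=O)OC(C)(C)C | intermediate
9 | tert-butyl 2-[4-({[tert-butyl(dimethyl)silyl]oxy}methyl)-6-ethenyl-6-methyl-5-methylidenecyclohex-3-en-1-yl]acetate (configuration as 8) | C=C[C@]1(C)C(=C)C(CO[Si](C)(C)C(C)(C)C)=CC[C@H]1CC(=O)OC(C)(C)C | intermediate
10 | tert-butyl 2-[4-({[tert-butyl(dimethyl)silyl]oxy}methyl)-6-ethenyl-6-methyl-5-methylidenecyclohex-3-en-1-yl]pent-4-enoate (C4 epimers) | C=C[C@]1(C)C(=C)C(CO[Si](C)(C)C(C)(C)C)=CC[C@H]1C(CC=C)C(=O)OC(C)(C)C | intermediate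
11 | tert-butyl 2-[4-({[tert-butyl(dimethyl)silyl]oxy}methyl)-6-ethenyl-6-methyl-5-methylidenecyclohex-3-en-1-yl]-2-methylpent-4-enoate (quaternary C4) | C=C[C@]1(C)C(=C)C(CO[Si](C)(C)C(C)(C)C)=CC[C@H]1[C@@](C)(CC=C)C(=O)OC(C)(C)C | intermediate
12 | tert-butyl 6-({[tert-butyl(dimethyl)silyl]oxy}methyl)-1,4a-dimethyl-5-methylidene-1,2,4a,5,8,8a-hexahydronaphthalene-1-carboxylate (trans-fused; C10 CH3 β, H5 α, C4 CH3 β, CO2tBu α) | C=C1C(CO[Si](C)(C)C(C)(C)C)=CC[C@@H]2[C@]1(C)C=CC[C@@]2(C)C(=O)OC(C)(C)C | intermediate
13 | 1-bromo-3-methylbutan-2-one | CC(C)C(=O)CBr | starting material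
14 | B-alkyl-9-BBN adduct of 12 (boron on C11, H9 α; not isolated) | C([C@H]1C(CO[Si](C)(C)C(C)(C)C)=CC[C@@H]2[C@]1(C)C=CC[C@@]2(C)C(=O)OC(C)(C)C)B1C2CCCC1CCC2 | intermediate
15 | tert-butyl 6-({[tert-butyl(dimethyl)silyl]oxy}methyl)-1,4a-dimethyl-5-(4-methyl-3-oxopentyl)-1,2,4a,5,8,8a-hexahydronaphthalene-1-carboxylate (H9 α) | CC(C)C(=O)CC[C@H]1C(CO[Si](C)(C)C(C)(C)C)=CC[C@@H]2[C@]1(C)C=CC[C@@]2(C)C(=O)OC(C)(C)C | intermediate
16 | tert-butyl 6-({[tert-butyl(dimethyl)silyl]oxy}methyl)-1,4a-dimethyl-5-(4-methyl-3-oxopentyl)-1,2,3,4,4a,5,8,8a-octahydronaphthalene-1-carboxylate | CC(C)C(=O)CC[C@H]1C(CO[Si](C)(C)C(C)(C)C)=CC[C@@H]2[C@]1(C)CCC[C@@]2(C)C(=O)OC(C)(C)C | intermediate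
17 | tert-butyl 6-(hydroxymethyl)-1,4a-dimethyl-5-(4-methyl-3-oxopentyl)-1,2,3,4,4a,5,8,8a-octahydronaphthalene-1-carboxylate | CC(C)C(=O)CC[C@H]1C(CO)=CC[C@@H]2[C@]1(C)CCC[C@@]2(C)C(=O)OC(C)(C)C | intermediate
18 | tert-butyl 6-formyl-1,4a-dimethyl-5-(4-methyl-3-oxopentyl)-1,2,3,4,4a,5,8,8a-octahydronaphthalene-1-carboxylate | CC(C)C(=O)CC[C@H]1C(C=O)=CC[C@@H]2[C@]1(C)CCC[C@@]2(C)C(=O)OC(C)(C)C | intermediate
19 | 5-(tert-butoxycarbonyl)-5,8a-dimethyl-1-(4-methyl-3-oxopentyl)-1,4,4a,5,6,7,8,8a-octahydronaphthalene-2-carboxylic acid | CC(C)C(=O)CC[C@H]1C(C(=O)O)=CC[C@@H]2[C@]1(C)CCC[C@@]2(C)C(=O)OC(C)(C)C | intermediate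
20 | (4R,5R,9R,10S)-13-oxo-13,14-secoabiet-7-ene-14,18-dioic acid | CC(C)C(=O)CC[C@H]1C(C(=O)O)=CC[C@@H]2[C@]1(C)CCC[C@@]2(C)C(=O)O | target

**Step count and risks**

Total step count: 14. Longest linear sequence: 13 steps (1 → 2 → 3 → 8 → 9 → 10 → 11 → 12 → 15 → 16 → 17 → 18 → 19 → 20).

The three steps most likely to fail:

Step 4. Enantiofacial control may be poor, or the acid-sensitive vinylallene may decay under the cationic catalyst, because this catalyst class has not been used with this diene class. The fallback sets out from 3 and 7. The Me2AlCl-promoted cycloaddition in CH2Cl2 at −78 °C, a known reaction type for vinylallenes and enals, gives the racemic cycloadduct F1. Condensation with (1R,2R)-N,N'-dimethyl-1,2-diphenylethane-1,2-diamine (Et2O, molecular sieves) gives the aminal of the wanted enantiomer F2 and the diastereomeric aminal F3, which are separated by chromatography. Mild aqueous acid hydrolysis of F2 comes back to the route at 8.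

Step 7. The electrophile may attack the unintended face of the C4 enolate, which would give the C4 epimer. The fallback sets out from 9 and exchanges the order of the two alkylations. Methylation (LiN(iPr)2, MeI) gives the 2-methyl ester F4, and the second alkylation with allyl bromide then places allyl on the face that methyl takes in step 7, so the configuration at C4 is the opposite of that from the original order. It comes back to the route at 11.

Step 9. The boron-to-carbon transfer may fail, with protodeboronation or self-condensation of the bromo ketone enolate in place of 1,2-migration. The fallback sets out from 12. Hydroboration–oxidation (9-BBN; NaOH, H2O2) gives the primary alcohol F5 with the same α-face delivery of hydrogen to C9. Dess–Martin periodinane gives the aldehyde F6, which is used at once. Wittig reaction with 3-methyl-1-(triphenyl-λ5-phosphanylidene)butan-2-one gives the (E)-enone F7. Hydrogenation over RhCl(PPh3)3 saturates the enone C=C bond together with C1=C2 and comes back to the route at 16.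

**Further compounds**

F1 | step 4 | racemic cycloadduct (8 and its enantiomer) | O=C[C@]1(C)C(=C)C(CO[Si](C)(C)C(C)(C)C)=CC[C@H]1CC(=O)OC(C)(C)C.O=C[C@@]1(C)C(=C)C(CO[Si](C)(C)C(C)(C)C)=CC[C@@H]1CC(=O)OC(C)(C)C
F2 | step 4 | aminal of 8 with (1R,2R)-N,N'-dimethyl-1,2-diphenylethane-1,2-diamine (1,3-dimethyl-4,5-diphenylimidazolidin-2-yl in place of formyl) | CN1C([C@]2(C)C(=C)C(CO[Si](C)(C)C(C)(C)C)=CC[C@H]2CC(=O)OC(C)(C)C)N(C)[C@H](c3ccccc3)[C@H]1c4ccccc4
F3 | step 4 | diastereomeric aminal from the enantiomer of 8 | CN1C([C@@]2(C)C(=C)C(CO[Si](C)(C)C(C)(C)C)=CC[C@@H]2CC(=O)OC(C)(C)C)N(C)[C@H](c3ccccc3)[C@H]1c4ccccc4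
F4 | step 7 | tert-butyl 2-[4-({[tert-butyl(dimethyl)silyl]oxy}methyl)-6-ethenyl-6-methyl-5-methylidenecyclohex-3-en-1-yl]propanoate (C4 epimers) | C=C[C@]1(C)C(=C)C(CO[Si](C)(C)C(C)(C)C)=CC[C@H]1C(C)C(=O)OC(C)(C)C
F5 | step 9 | tert-butyl 6-({[tert-butyl(dimethyl)silyl]oxy}methyl)-5-(hydroxymethyl)-1,4a-dimethyl-1,2,4a,5,8,8a-hexahydronaphthalene-1-carboxylate (H9 α) | OC[C@H]1C(CO[Si](C)(C)C(C)(C)C)=CC[C@@H]2[C@]1(C)C=CC[C@@]2(C)C(=O)OC(C)(C)C
F6 | step 9 | tert-butyl 6-({[tert-butyl(dimethyl)silyl]oxy}methyl)-5-formyl-1,4a-dimethyl-1,2,4a,5,8,8a-hexahydronaphthalene-1-carboxylate | O=C[C@H]1C(CO[Si](C)(C)C(C)(C)C)=CC[C@@H]2[C@]1(C)C=CC[C@@]2(C)C(=O)OC(C)(C)C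
F7 | step 9 | tert-butyl 6-({[tert-butyl(dimethyl)silyl]oxy}methyl)-1,4a-dimethyl-5-[(1E)-4-methyl-3-oxopent-1-en-1-yl]-1,2,4a,5,8,8a-hexahydronaphthalene-1-carboxylate | CC(C)C(=O)/C=C/[C@H]1C(CO[Si](C)(C)C(C)(C)C)=CC[C@@H]2[C@]1(C)C=CC[C@@]2(C)C(=O)OC(C)(C)C
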